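## Analysis of the target

Acredinone A (26) is a 2,3-diaryl-1H-inden-1-one. Ring A is fused to the five-membered enone (C1 ketone, C2=C3, C3a to C7a) and carries OH at C4, methyl at C6 and OMe at C7. C3 bears ring D, a 2,6-dimethoxyphenyl group. C2 bears ring B, whose carbon B2 carries the ketone C8 and, through it, ring E, a second 2,6-dimethoxyphenyl group. There is no stereogenic centre; the C2–B1 and C3–ring D axes are hindered, but the target is specified without descriptors, so nothing has to be controlled. The sensitive parts are the two free phenols (C4–OH and B3–OH), each para to a methoxy group and therefore easily oxidized, the indenone, and the electron-rich dimethoxyphenyl rings, which take up electrophilic halogen readily. The difficulty is crowding: C2 and C3 each carry an arene with two ortho substituents, rings A and B are both pentasubstituted, and the para oxygens on each ring must end up differentiated as OH and OMe. The strategy rests on ring B being a 4-methoxyphenol with OMe at B6, methyl at B5, hydrogen at B4, OH at B3 and carbon substituents only at B1 and B2. This is the pattern a Dötz benzannulation delivers: B6 with its OMe from a methoxycarbene carbon, B5 and B4 from an isopropenyl group, B3 with its free OH from a carbonyl ligand, and B1–B2 from an alkyne that is already bonded to C2.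

## Retrosynthetic reasoning

**26 back to 23.** Three functional-group operations are removed first: cleavage of the C4 methoxymethyl acetal (25), oxidation of the C8 carbinol to the ketone (24), and desilylation (23). C8 is carried as a silyl-protected carbinol because this keeps the alkyne of the key step electronically unbiased. It also makes the substituent on that alkyne carbon an sp3-branched, bulky group, which the regiochemistry of the key step needs.

**23 back to 16 and 21.** Ring B is cut at B6–B1, B2–B3 and B3–B4. This leaves the alkyne B1≡B2 on the indenone (16), the carbene complex 21 and one of its own carbonyl ligands. The cut is made here because the crowded C2–B1 bond then never has to be formed by joining two hindered sp2 carbons. It also means the OMe/OH difference on ring B arises automatically. The forward reaction must insert the alkyne with the silyloxybenzyl carbon next to the carbonyl-derived carbon and must follow the phenol pathway; the first product is the chromium arene complex 22.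

**21 back to 17 and 18.** The carbene complex comes from the organolithium 19 (made from 17) adding to a carbonyl ligand of 18 to give the acylate 20, followed by O-methylation.

**16 back to 15 and 4.** The C2–C(sp) bond is cut as a Sonogashira coupling. A linear alkyne is the slimmest carbon nucleophile that can be brought to C2 between the C1 carbonyl and ring D. The forward reaction needs oxidative addition into the C2–Br bond of an α-bromoenone, which is an activated position.

**4 back to 1.** The propargylic silyl ether 4 comes from alcohol 3, which is the adduct of an ethynyl nucleophile with aldehyde 1.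

**15 back to 14.** The five-membered ring is cut at C3–C3a together with the C2–Br bond. In the forward direction a bromine atom adds to the alkyne carbon next to the carbonyl of ynone 14, and the resulting C3 vinyl radical closes onto the free ortho carbon of the aroyl ring. Ring formation and installation of the C2 handle are thus combined, and the indenone oxidation level is reached directly.

**14 back to 11 and 2.** The C1–C2 bond is cut as an acetylide addition (12, from 2) to aldehyde 11, giving 13, followed by oxidation. Alkyne 2 comes from aldehyde 1 by one-carbon homologation, so 1 supplies both ring D and ring E.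

**11 back to 5.** The aldehyde carbon is placed by halogen–lithium exchange on bromide 9 (via 10), so the bromine of 5 fixes the position of C1. The C4 oxygen is introduced into anisole 6 (from 5 by O-methylation) by sterically controlled C–H borylation (7) and oxidation to phenol 8. That phenol is protected as the small methoxymethyl ether 9.

## Alternatives that were turned down

**Alternative 1: Nazarov-type closure onto ring A.**
- Disconnection: C3–C3a, leading back to the α-aryl chalcone A1, in which the C1 carbonyl carries ring A, C2 the complete ring B with C8 and ring E, and C3 ring D.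
- Forward key step: a strong Lewis acid activates the C1 carbonyl and the cation closes by 4π electrocyclization through the C7a–C3a bond of ring A. Rearomatization gives the trans-2,3-diarylindan-1-one A2. Dehydrogenation across C2–C3 and removal of the acetates would then be needed to reach 26.
- For: this is a classical ring closure; the C3 cation is well stabilized by ring D; the trans relationship in A2 is irrelevant because both centres disappear; all five rings are in place before the key step.
- Against:
  - The attacking carbon of ring A is meta to its methoxy group and sits on an acylated ring, so the closure has to break the aromaticity of a poorly nucleophilic arene.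
  - The C8 ketone of A1 competes for the Lewis acid.
  - A1 needs a separately built pentasubstituted ring B, its attachment to C2, and a condensation with the hindered aldehyde 1, so the crowding is only moved upstream.
  - A2 is at the wrong oxidation level. The late dehydrogenation needs enolization at the shielded C2 under oxidizing conditions in a molecule that carries two protected hydroquinone monoethers.
- Comparison: Alternative 1 is stronger in one respect: the ring B substitution is never in question and no stoichiometric metal carbene is used. The chosen route offers instead the indenone oxidation level from 15 onward, no separate synthesis of ring B, and only three simple steps after the key step.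

**Alternative 2: Twofold silyloxyfuran Diels–Alder.**
- Disconnection: rings A and B are both cut (C4–C3a, C7–C7a, B3–B2, B6–B1), leading to the open-chain bis-ynone A3 and two molecules of the silyloxyfuran A4.
- Forward key step: on heating, each ynone adds one molecule of A4 and the oxygen bridges open to the phenols, giving A5.
- For: two arenes form in one operation from a linear precursor, and both rings use the same diene. The polarity is matched: the nucleophilic C5 of A4 meets the β-carbon of each ynone. The para oxygens emerge differentiated as OH and silyl ether.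
- Against:
  - Silyloxyfurans tend to give vinylogous conjugate addition rather than cycloaddition with β-substituted ynones.
  - A3 has an acidic propargylic CH2 next to a silyloxy-bearing carbon and is prone to elimination and allene formation on heating.
  - After the key step the hardest work remains: the five-membered ring and the tetrasubstituted C2=C3 bond must still be made, by condensation of the C2 methylene onto the hindered C3 diaryl ketone, after methylation, desilylation and oxidation at C1.
- Comparison: Alternative 2 is stronger on ring-forming economy and avoids chromium. The chosen route secures the five-membered ring and the C2=C3 bond before its risky step, so success in step 13 leaves only routine chemistry.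

**Alternative 3: Aryl radical addition and cyclization.**
- Disconnection: C2–B1 and C3–C3a together, leading to the ring A–ring D propynone A6 and the ring B diazonium salt A7.
- Forward key step: a ruthenium polypyridyl photocatalyst under visible light reduces A7 to the B1 aryl radical. This adds to C2 of A6, and the C3 vinyl radical closes onto ring A to give acredinone A diacetate A8.
- For: it is the most convergent plan. The whole skeleton forms in one catalytic step from two halves, the reaction class is known for simple aryl diazonium salts, and only deacetylation follows.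
- Against:
  - The B1 radical is flanked by OMe and an aroyl group and must add bimolecularly to a disubstituted alkyne carbon.
  - Intramolecular escapes are expected to be faster: a 1,5-hydrogen shift from the B6 methoxy group, and Pschorr-type attack on ring E.
  - A7 requires a pentasubstituted aniline carrying the diaryl ketone, which is a long synthesis of its own.
- Comparison: Alternative 3 is stronger in convergence and in using a catalytic metal. The chosen route never makes C2–B1 by attack at a hindered centre and needs no prefabricated ring B, since that ring is assembled from an alkyne, a carbonyl ligand and a four-carbon carbene ligand.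

Key step: step 13

Remark on the chemistry: because the target carries no stereodescriptor, the hindered aryl axes are not controlled. Every compound containing the C8 carbinol centre is carried as a racemate (SMILES show one enantiomer), possibly as rotamers about C2–B1 that converge once C8 is a ketone.

## Steps

Step 1
Reactants: 1 2,6-dimethoxybenzaldehyde
Product: 2 2-ethynyl-1,3-dimethoxybenzene
Conditions: dimethyl (1-diazo-2-oxopropyl)phosphonate, K2CO3, MeOH, rt
Reagents that add atoms: dimethyl (1-diazo-2-oxopropyl)phosphonate (Ohira–Bestmann reagent), COP(=O)(OC)C(=[N+]=[N-])C(C)=O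
Why: Seyferth–Gilbert homologation in the Ohira–Bestmann variant converts a non-enolizable aryl aldehyde into the terminal alkyne under mild base, which the two methoxy groups tolerate.

Step 2
Reactants: 1 2,6-dimethoxybenzaldehyde
Product: 3 rac-1-(2,6-dimethoxyphenyl)prop-2-yn-1-ol
Conditions: HC≡CMgBr, THF, 0 °C to rt
Reagents that add atoms: ethynylmagnesium bromide, C#C[Mg]Br
Why: Grignard 1,2-addition to an aldehyde; the new C8 centre is formed as a racemate, which is sufficient because it ends as a ketone.

Step 3
Reactants: 3 rac-1-(2,6-dimethoxyphenyl)prop-2-yn-1-ol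
Product: 4 rac-tert-butyl{[1-(2,6-dimethoxyphenyl)prop-2-yn-1-yl]oxy}dimethylsilane
Conditions: TBSCl, imidazole, DMF, rt
Reagents that add atoms: tert-butyldimethylsilyl chloride, CC(C)(C)[Si](C)(C)Cl
Why: Standard silylation of a secondary alcohol; the silyl ether removes the acidic OH before the couplings and makes this propargylic carbon the bulky alkyne substituent needed in step 13.

Step 4
Reactants: 5 2-bromo-6-methylphenol
Product: 6 1-bromo-2-methoxy-3-methylbenzene
Conditions: MeI, K2CO3, acetone, reflux
Reagents that add atoms: iodomethane, CI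
Why: Williamson O-methylation of a phenol; this oxygen becomes the C7 methoxy group.

Step 5
Reactants: 6 1-bromo-2-methoxy-3-methylbenzene
Product: 8 3-bromo-4-methoxy-5-methylphenol, via aryl pinacolboronate 7 (not isolated)
Conditions: [Ir(OMe)(cod)]2 (cat.), 4,4'-di-tert-butyl-2,2'-bipyridine, B2pin2, THF, 80 °C; then KHSO5 (Oxone), acetone/H2O, rt
Reagents that add atoms: bis(pinacolato)diboron, CC1(C)OB(OC1(C)C)B1OC(C)(C)C(C)(C)O1 (boron group of 7); potassium peroxymonosulfate, [K+].[O-]S(=O)(=O)OO (oxygen of 8)
Why: Iridium-catalysed C–H borylation is sterically governed and should take the only C–H with no ortho substituent (para to OMe) while leaving the C–Br bond intact; oxidation of the C–B bond then gives the phenol in one pot.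

Step 6
Reactants: 8 3-bromo-4-methoxy-5-methylphenol
Product: 9 1-bromo-2-methoxy-5-(methoxymethoxy)-3-methylbenzene
Conditions: MOMCl, i-Pr2NEt, CH2Cl2, 0 °C to rt
Reagents that add atoms: chloromethyl methyl ether, COCCl
Why: Phenol protection as a methoxymethyl acetal, chosen because it is small (it will sit next to the carbon attacked in step 10), stable to organolithiums, amines, fluoride and MnO2, and removable at the end with acid.

Step 7
Reactants: 9 1-bromo-2-methoxy-5-(methoxymethoxy)-3-methylbenzene
Product: 11 2-methoxy-5-(methoxymethoxy)-3-methylbenzaldehyde, via aryllithium 10 (not isolated)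
Conditions: n-BuLi, THF, −78 °C; then DMF, −78 °C to 0 °C; aq. NH4Cl
Reagents that add atoms: N,N-dimethylformamide, CN(C)C=O
Why: Bromine–lithium exchange at −78 °C is much faster than acetal-directed deprotonation, so the formyl group is placed exactly where bromine was; formylation of an aryllithium with DMF.

Step 8
Reactants: 2 2-ethynyl-1,3-dimethoxybenzene; 11 2-methoxy-5-(methoxymethoxy)-3-methylbenzaldehyde
Product: 13 rac-3-(2,6-dimethoxyphenyl)-1-[2-methoxy-5-(methoxymethoxy)-3-methylphenyl]prop-2-yn-1-ol, via lithium acetylide 12 (not isolated)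
Conditions: n-BuLi, THF, −78 °C; then 11, −78 °C to 0 °C
Reagents that add atoms: none
Why: Addition of a lithium acetylide to an aryl aldehyde forms the C1–C2 bond; the carbinol centre is racemic and is removed in the next step.

Step 9
Reactants: 13 rac-3-(2,6-dimethoxyphenyl)-1-[2-methoxy-5-(methoxymethoxy)-3-methylphenyl]prop-2-yn-1-ol
Product: 14 3-(2,6-dimethoxyphenyl)-1-[2-methoxy-5-(methoxymethoxy)-3-methylphenyl]prop-2-yn-1-one
Conditions: MnO2 (activated), CH2Cl2, rt
Reagents that add atoms: none
Why: MnO2 oxidizes benzylic-propargylic alcohols selectively to ynones under neutral conditions that leave the acetal and the aryl ethers untouched.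

Step 10
Reactants: 14 3-(2,6-dimethoxyphenyl)-1-[2-methoxy-5-(methoxymethoxy)-3-methylphenyl]prop-2-yn-1-one
Product: 15 2-bromo-3-(2,6-dimethoxyphenyl)-7-methoxy-4-(methoxymethoxy)-6-methyl-1H-inden-1-one
Conditions: KBr, K2S2O8, KHCO3, MeCN/H2O, 80 °C
Reagents that add atoms: potassium bromide, [K+].[Br-]
Why: Radical addition–cyclization cascade of a 1,3-diarylpropynone: a bromine atom from persulfate oxidation of bromide adds to the alkyne carbon next to the carbonyl, the C3 vinyl radical closes onto the only free ortho carbon of the aroyl ring (C3–C3a), and oxidation with loss of a proton restores ring A. Radical rather than electrophilic bromine is used (excess bromide, buffer) so that the C7 methoxy oxygen and ring D are not engaged.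

Step 11
Reactants: 15 2-bromo-3-(2,6-dimethoxyphenyl)-7-methoxy-4-(methoxymethoxy)-6-methyl-1H-inden-1-one; 4 rac-tert-butyl{[1-(2,6-dimethoxyphenyl)prop-2-yn-1-yl]oxy}dimethylsilane
Product: 16 rac-2-{3-[(tert-butyldimethylsilyl)oxy]-3-(2,6-dimethoxyphenyl)prop-1-yn-1-yl}-3-(2,6-dimethoxyphenyl)-7-methoxy-4-(methoxymethoxy)-6-methyl-1H-inden-1-one
Conditions: Pd(PPh3)2Cl2 (cat.), CuI (cat.), Et3N, THF, 50 °C, degassed
Reagents that add atoms: none
Why: Sonogashira coupling at an α-bromoenone, whose C–Br bond is activated toward oxidative addition; the linear alkyne reaches C2 between the carbonyl and ring D, where an aryl partner would not fit easily.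

Step 12
Reactants: 17 2-bromopropene; 18 hexacarbonylchromium, Cr(CO)6
Product: 21 pentacarbonyl[methoxy(prop-1-en-2-yl)carbene]chromium, via isopropenyllithium 19 (not isolated), via lithium acylchromate 20 (not isolated)
Conditions: t-BuLi (2 equiv), Et2O, −78 °C; Cr(CO)6, Et2O, 0 °C to rt; then Me3OBF4, CH2Cl2/H2O, 0 °C
Reagents that add atoms: trimethyloxonium tetrafluoroborate, C[O+](C)C.F[B-](F)(F)F
Why: Fischer carbene synthesis: the alkenyllithium adds to a carbonyl ligand of Cr(CO)6 and the acylate oxygen is methylated by the hard oxonium salt.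

Step 13
Reactants: 16 rac-2-{3-[(tert-butyldimethylsilyl)oxy]-3-(2,6-dimethoxyphenyl)prop-1-yn-1-yl}-3-(2,6-dimethoxyphenyl)-7-methoxy-4-(methoxymethoxy)-6-methyl-1H-inden-1-one; 21 pentacarbonyl[methoxy(prop-1-en-2-yl)carbene]chromium
Product: 23 rac-2-{2-[(tert-butyldimethylsilyl)oxy(2,6-dimethoxyphenyl)methyl]-3-hydroxy-6-methoxy-5-methylphenyl}-3-(2,6-dimethoxyphenyl)-7-methoxy-4-(methoxymethoxy)-6-methyl-1H-inden-1-one, via tricarbonylchromium arene complex 22 (not isolated)
Conditions: 21 (2 equiv), THF, 55 °C, Ar, degassed; then air, CH2Cl2, rt
Reagents that add atoms: none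
Why: Thermal loss of one cis carbonyl ligand from 21 opens a site on chromium; the alkyne of 16 coordinates and inserts into the Cr=C bond so that the carbene carbon (future B6 with its OMe) bonds to the alkyne carbon attached to C2 (B1), and the new carbene carbon B2 takes up a carbonyl ligand to give a chromium-bound dienylketene (B2–B3). Ring B then closes by a thermal 6π electrocyclization of this dienylketene between the ketene carbon B3 and the CH2 terminus of the former isopropenyl group (B3–B4), and tautomerization of the cyclohexadienone gives the phenol as its Cr(CO)3 complex 22, from which air releases 23. The closest known reaction type is the Dötz benzannulation of alkenyl(alkoxy)carbene chromium complexes with internal alkynes, silyl propargyl ethers included, to 4-alkoxyphenols. No stereocentre is created: C8 is a spectator, the planar chirality of 22 vanishes on decomplexation, and rotamers about C2–B1 converge at the ketone stage. The step needs one regiochemical outcome, the silyloxybenzyl carbon next to the carbonyl-derived carbon B3; the steric rule of the reaction predicts this if the sp3 carbon bearing OTBS and ring E is the more space-demanding alkyne substituent during insertion. It also needs the phenol pathway to prevail over cyclobutenone and five-membered-ring by-products, which alkenyl complexes in THF generally favour, and the tetrasubstituted indenone alkene is too hindered to intercept the carbene.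

Step 14
Reactants: 23 rac-2-{2-[(tert-butyldimethylsilyl)oxy(2,6-dimethoxyphenyl)methyl]-3-hydroxy-6-methoxy-5-methylphenyl}-3-(2,6-dimethoxyphenyl)-7-methoxy-4-(methoxymethoxy)-6-methyl-1H-inden-1-one
Product: 24 rac-2-{2-[(2,6-dimethoxyphenyl)(hydroxy)methyl]-3-hydroxy-6-methoxy-5-methylphenyl}-3-(2,6-dimethoxyphenyl)-7-methoxy-4-(methoxymethoxy)-6-methyl-1H-inden-1-one
Conditions: Bu4NF, AcOH, THF, rt to 40 °C, Ar
Reagents that add atoms: none
Why: Fluoride cleavage of the silyl ether; buffering with acetic acid keeps the medium near neutral, so neither the phenolate is exposed to air oxidation nor the very electron-rich benzhydrol to ionization.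

Step 15
Reactants: 24 rac-2-{2-[(2,6-dimethoxyphenyl)(hydroxy)methyl]-3-hydroxy-6-methoxy-5-methylphenyl}-3-(2,6-dimethoxyphenyl)-7-methoxy-4-(methoxymethoxy)-6-methyl-1H-inden-1-one
Product: 25 2-[2-(2,6-dimethoxybenzoyl)-3-hydroxy-6-methoxy-5-methylphenyl]-3-(2,6-dimethoxyphenyl)-7-methoxy-4-(methoxymethoxy)-6-methyl-1H-inden-1-one
Conditions: MnO2 (activated), CH2Cl2, rt
Reagents that add atoms: none
Why: MnO2 oxidation of a doubly benzylic alcohol to the diaryl ketone under neutral, heterogeneous conditions, chosen because it normally leaves 4-alkoxyphenols alone, unlike hypervalent iodine or quinone oxidants; the C8 stereocentre is removed here.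

Step 16
Reactants: 25 2-[2-(2,6-dimethoxybenzoyl)-3-hydroxy-6-methoxy-5-methylphenyl]-3-(2,6-dimethoxyphenyl)-7-methoxy-4-(methoxymethoxy)-6-methyl-1H-inden-1-one
Product: 26 acredinone A, 2-[2-(2,6-dimethoxybenzoyl)-3-hydroxy-6-methoxy-5-methylphenyl]-3-(2,6-dimethoxyphenyl)-4-hydroxy-7-methoxy-6-methyl-1H-inden-1-one
Conditions: HCl (cat.), MeOH, 40 °C
Reagents that add atoms: none
Why: Acid-catalysed acetal exchange transfers the methoxymethyl group to methanol and frees the C4 phenol; the aryl methyl ethers, the ketones and the indenone are stable to these conditions, and the acid-sensitive benzhydrol is already oxidized.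

## Compound list

1 | 2,6-dimethoxybenzaldehyde | COc1cccc(OC)c1C=O | starting material
2 | 2-ethynyl-1,3-dimethoxybenzene | C#Cc1c(OC)cccc1OC | intermediate
3 | rac-1-(2,6-dimethoxyphenyl)prop-2-yn-1-ol (one enantiomer drawn) | C#C[C@H](O)c1c(OC)cccc1OC | intermediate
4 | rac-tert-butyl{[1-(2,6-dimethoxyphenyl)prop-2-yn-1-yl]oxy}dimethylsilane (one enantiomer drawn) | C#C[C@H](O[Si](C)(C)C(C)(C)C)c1c(OC)cccc1OC | intermediate
5 | 2-bromo-6-methylphenol | Cc1cccc(Br)c1O | starting material
6 | 1-bromo-2-methoxy-3-methylbenzene | COc1c(C)cccc1Br | intermediate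
7 | 2-(3-bromo-4-methoxy-5-methylphenyl)-4,4,5,5-tetramethyl-1,3,2-dioxaborolane (not isolated) | COc1c(C)cc(cc1Br)B1OC(C)(C)C(C)(C)O1 | intermediate
8 | 3-bromo-4-methoxy-5-methylphenol | COc1c(C)cc(O)cc1Br | intermediate
9 | 1-bromo-2-methoxy-5-(methoxymethoxy)-3-methylbenzene | COCOc1cc(C)c(OC)c(Br)c1 | intermediate
10 | [2-methoxy-5-(methoxymethoxy)-3-methylphenyl]lithium (not isolated) | [Li]c1cc(OCOC)cc(C)c1OC | intermediate
11 | 2-methoxy-5-(methoxymethoxy)-3-methylbenzaldehyde | COCOc1cc(C)c(OC)c(C=O)c1 | intermediate
12 | [(2,6-dimethoxyphenyl)ethynyl]lithium (not isolated) | [Li]C#Cc1c(OC)cccc1OC | intermediate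
13 | rac-3-(2,6-dimethoxyphenyl)-1-[2-methoxy-5-(methoxymethoxy)-3-methylphenyl]prop-2-yn-1-ol (one enantiomer drawn) | COCOc1cc(C)c(OC)c(c1)[C@H](O)C#Cc1c(OC)cccc1OC | intermediate
14 | 3-(2,6-dimethoxyphenyl)-1-[2-methoxy-5-(methoxymethoxy)-3-methylphenyl]prop-2-yn-1-one | COCOc1cc(C)c(OC)c(c1)C(=O)C#Cc1c(OC)cccc1OC | intermediate
15 | 2-bromo-3-(2,6-dimethoxyphenyl)-7-methoxy-4-(methoxymethoxy)-6-methyl-1H-inden-1-one | O=C1C(Br)=C(c2c(OC)cccc2OC)c2c(OCOC)cc(C)c(OC)c21 | intermediate
16 | rac-2-{3-[(tert-butyldimethylsilyl)oxy]-3-(2,6-dimethoxyphenyl)prop-1-yn-1-yl}-3-(2,6-dimethoxyphenyl)-7-methoxy-4-(methoxymethoxy)-6-methyl-1H-inden-1-one (one enantiomer drawn) | O=C1C(C#C[C@H](O[Si](C)(C)C(C)(C)C)c2c(OC)cccc2OC)=C(c2c(OC)cccc2OC)c2c(OCOC)cc(C)c(OC)c21 | intermediate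
17 | 2-bromopropene | C=C(C)Br | starting material
18 | hexacarbonylchromium, Cr(CO)6 | O=C=[Cr](=C=O)(=C=O)(=C=O)(=C=O)=C=O | starting material
19 | isopropenyllithium (not isolated) | [Li]C(C)=C | intermediate
20 | lithium pentacarbonyl(2-methylprop-2-enoyl)chromate (not isolated) | [Li+].C=C(C)C([O-])=[Cr](=C=O)(=C=O)(=C=O)(=C=O)=C=O | intermediate
21 | pentacarbonyl[methoxy(prop-1-en-2-yl)carbene]chromium | COC(C(C)=C)=[Cr](=C=O)(=C=O)(=C=O)(=C=O)=C=O | intermediate
22 | tricarbonylchromium complex of 23, Cr(CO)3 bound η6 to ring B (not isolated; the metal fragment is written as a separate part) | O=C1C(c2c(OC)c(C)cc(O)c2[C@H](O[Si](C)(C)C(C)(C)C)c2c(OC)cccc2OC)=C(c2c(OC)cccc2OC)c2c(OCOC)cc(C)c(OC)c21.[Cr](=C=O)(=C=O)=C=O | intermediate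
23 | rac-2-{2-[(tert-butyldimethylsilyl)oxy(2,6-dimethoxyphenyl)methyl]-3-hydroxy-6-methoxy-5-methylphenyl}-3-(2,6-dimethoxyphenyl)-7-methoxy-4-(methoxymethoxy)-6-methyl-1H-inden-1-one (one enantiomer drawn) | O=C1C(c2c(OC)c(C)cc(O)c2[C@H](O[Si](C)(C)C(C)(C)C)c2c(OC)cccc2OC)=C(c2c(OC)cccc2OC)c2c(OCOC)cc(C)c(OC)c21 | intermediate
24 | rac-2-{2-[(2,6-dimethoxyphenyl)(hydroxy)methyl]-3-hydroxy-6-methoxy-5-methylphenyl}-3-(2,6-dimethoxyphenyl)-7-methoxy-4-(methoxymethoxy)-6-methyl-1H-inden-1-one (one enantiomer drawn) | O=C1C(c2c(OC)c(C)cc(O)c2[C@H](O)c2c(OC)cccc2OC)=C(c2c(OC)cccc2OC)c2c(OCOC)cc(C)c(OC)c21 | intermediate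
25 | 2-[2-(2,6-dimethoxybenzoyl)-3-hydroxy-6-methoxy-5-methylphenyl]-3-(2,6-dimethoxyphenyl)-7-methoxy-4-(methoxymethoxy)-6-methyl-1H-inden-1-one | O=C1C(c2c(OC)c(C)cc(O)c2C(=O)c2c(OC)cccc2OC)=C(c2c(OC)cccc2OC)c2c(OCOC)cc(C)c(OC)c21 | intermediate
26 | acredinone A | COc1cccc(OC)c1C(=O)c1c(O)cc(C)c(OC)c1C1=C(c2c(OC)cccc2OC)c2c(O)cc(C)c(OC)c2C1=O | target

## Step count and least certain steps

Total: 16 steps. Longest linear sequence: 12 steps (5 to 26 through steps 4, 5, 6, 7, 8, 9, 10, 11, 13, 14, 15 and 16).

**Step 13 (key step).**
- Most likely failure: alkyne insertion in the reverse sense. Both alkyne substituents are large, and the indenyl carbon with its two flanking groups may behave as the bulkier one, which would transpose OH and OMe on ring B.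
- Second failure mode: the hindered alkyne may bind so slowly that the carbene complex decomposes first.
- Fallback (sets out from 9, uses 1 and 15, rejoins at 26): ring B is made from the same bromide that serves ring A, and the C2–B1 bond is closed by Suzuki–Miyaura coupling. Deprotonation of 9 with lithium tetramethylpiperidide at −78 °C, at the position between bromine and the acetal oxygen, and addition to 1 should give rac-[2-bromo-3-methoxy-6-(methoxymethoxy)-4-methylphenyl](2,6-dimethoxyphenyl)methanol F1. Dess–Martin oxidation would give the benzophenone F2. Miyaura borylation (B2pin2, KOAc, Pd(OAc)2, SPhos) would give the pinacol boronate F3. Coupling of F3 with 15 (Pd2(dba)3, SPhos, K3PO4, toluene/H2O) would give the bis(methoxymethyl) ether of acredinone A F4, and acidic methanol would then free both phenols to 26. This is the crowded biaryl coupling the main route avoids, but every step is known chemistry.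

**Step 10.**
- Most likely failures: electrophilic bromination of ring D or ring A competing with the radical chain; capture of a bromonium-activated alkyne by the C7 methoxy oxygen (chromone formation); closure at the methoxy-bearing ortho carbon; loss of the acetal in the acidic medium.
- Fallback (sets out from 11 and 2, rejoins at 16): a Larock indenone annulation. Lithiation of 11 between the formyl group and the acetal, through the in situ lithium α-amino alkoxide, followed by iodine should give 2-iodo-6-methoxy-3-(methoxymethoxy)-5-methylbenzaldehyde F5. Silylation of 2 (n-BuLi, Me3SiCl) gives [(2,6-dimethoxyphenyl)ethynyl]trimethylsilane F6. Annulation of F5 with F6 (Pd(OAc)2, Na2CO3, Bu4NCl, DMF, 100 °C) should place silicon at C2 and give the 2-(trimethylsilyl)indenone F7. Iododesilylation with ICl at low temperature would give the 2-iodoindenone F8, and Sonogashira coupling of F8 with 4 returns to 16.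

**Step 11.**
- Most likely failure: slow oxidative addition at the shielded C2–Br bond, so that copper-mediated oxidative dimerization of 4 and reduction of the bromide dominate.
- Fallback (sets out from 4 and 15, rejoins at 16): a Stille coupling without copper acetylide or amine. Stannylation of 4 (n-BuLi, Bu3SnCl) gives the alkynylstannane F9, which is coupled with 15 using Pd2(dba)3 and AsPh3 in DMF.

**Step 15.**
- Most likely failure: oxidation of the electron-rich ring B phenol to quinone-type products, competing with slow oxidation of the hindered carbinol.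
- Fallback (sets out from 24, rejoins at 25): the phenol is masked first. Selective O-allylation of 24 (allyl bromide, K2CO3, acetone) gives the allyl ether F10. Dess–Martin oxidation, now safe, gives the ketone F11. Deallylation with Pd(PPh3)4 and morpholine returns to 25.

## Further compounds

F1 | step 13 | rac-[2-bromo-3-methoxy-6-(methoxymethoxy)-4-methylphenyl](2,6-dimethoxyphenyl)methanol (one enantiomer drawn) | COCOc1cc(C)c(OC)c(Br)c1[C@H](O)c1c(OC)cccc1OC
F2 | step 13 | [2-bromo-3-methoxy-6-(methoxymethoxy)-4-methylphenyl](2,6-dimethoxyphenyl)methanone | COCOc1cc(C)c(OC)c(Br)c1C(=O)c1c(OC)cccc1OC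
F3 | step 13 | (2,6-dimethoxyphenyl)[3-methoxy-6-(methoxymethoxy)-4-methyl-2-(4,4,5,5-tetramethyl-1,3,2-dioxaborolan-2-yl)phenyl]methanone | COCOc1cc(C)c(OC)c(B2OC(C)(C)C(C)(C)O2)c1C(=O)c1c(OC)cccc1OC
F4 | step 13 | 2-[2-(2,6-dimethoxybenzoyl)-6-methoxy-3-(methoxymethoxy)-5-methylphenyl]-3-(2,6-dimethoxyphenyl)-7-methoxy-4-(methoxymethoxy)-6-methyl-1H-inden-1-one | O=C1C(c2c(OC)c(C)cc(OCOC)c2C(=O)c2c(OC)cccc2OC)=C(c2c(OC)cccc2OC)c2c(OCOC)cc(C)c(OC)c21
F5 | step 10 | 2-iodo-6-methoxy-3-(methoxymethoxy)-5-methylbenzaldehyde | COCOc1cc(C)c(OC)c(C=O)c1I
F6 | step 10 | [(2,6-dimethoxyphenyl)ethynyl]trimethylsilane | C[Si](C)(C)C#Cc1c(OC)cccc1OC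
F7 | step 10 | 3-(2,6-dimethoxyphenyl)-7-methoxy-4-(methoxymethoxy)-6-methyl-2-(trimethylsilyl)-1H-inden-1-one | O=C1C([Si](C)(C)C)=C(c2c(OC)cccc2OC)c2c(OCOC)cc(C)c(OC)c21
F8 | step 10 | 3-(2,6-dimethoxyphenyl)-2-iodo-7-methoxy-4-(methoxymethoxy)-6-methyl-1H-inden-1-one | O=C1C(I)=C(c2c(OC)cccc2OC)c2c(OCOC)cc(C)c(OC)c21
F9 | step 11 | rac-tributyl{3-[(tert-butyldimethylsilyl)oxy]-3-(2,6-dimethoxyphenyl)prop-1-yn-1-yl}stannane (one enantiomer drawn) | CCCC[Sn](CCCC)(CCCC)C#C[C@H](O[Si](C)(C)C(C)(C)C)c1c(OC)cccc1OC
F10 | step 15 | rac-2-{3-(allyloxy)-2-[(2,6-dimethoxyphenyl)(hydroxy)methyl]-6-methoxy-5-methylphenyl}-3-(2,6-dimethoxyphenyl)-7-methoxy-4-(methoxymethoxy)-6-methyl-1H-inden-1-one (one enantiomer drawn) | O=C1C(c2c(OC)c(C)cc(OCC=C)c2[C@H](O)c2c(OC)cccc2OC)=C(c2c(OC)cccc2OC)c2c(OCOC)cc(C)c(OC)c21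
F11 | step 15 | 2-[3-(allyloxy)-2-(2,6-dimethoxybenzoyl)-6-methoxy-5-methylphenyl]-3-(2,6-dimethoxyphenyl)-7-methoxy-4-(methoxymethoxy)-6-methyl-1H-inden-1-one | O=C1C(c2c(OC)c(C)cc(OCC=C)c2C(=O)c2c(OC)cccc2OC)=C(c2c(OC)cccc2OC)c2c(OCOC)cc(C)c(OC)c21
A1 | alternative 1 | (E)-α-aryl chalcone: 3-acetoxy-2-(2,6-dimethoxybenzoyl)-6-methoxy-5-methylphenyl at C2, 5-acetoxy-2-methoxy-3-methylphenyl on the C1 carbonyl, 2,6-dimethoxyphenyl at C3 | COc1c(C)cc(OC(C)=O)cc1C(=O)/C(=C/c1c(OC)cccc1OC)c1c(OC)c(C)cc(OC(C)=O)c1C(=O)c1c(OC)cccc1OC
A2 | alternative 1 | racemic trans-2,3-diarylindan-1-one diacetate (one enantiomer drawn) | O=C1[C@@H](c2c(OC)c(C)cc(OC(C)=O)c2C(=O)c2c(OC)cccc2OC)[C@H](c2c(OC)cccc2OC)c2c(OC(C)=O)cc(C)c(OC)c21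
A3 | alternative 2 | rac-4-[(tert-butyldimethylsilyl)oxy]-1,8-bis(2,6-dimethoxyphenyl)octa-2,6-diyne-1,8-dione (one enantiomer drawn) | COc1cccc(OC)c1C(=O)C#C[C@H](O[Si](C)(C)C(C)(C)C)CC#CC(=O)c1c(OC)cccc1OC
A4 | alternative 2 | triisopropyl[(4-methylfuran-2-yl)oxy]silane | Cc1coc(O[Si](C(C)C)(C(C)C)C(C)C)c1
A5 | alternative 2 | open-chain bis-aryl ketone with rings A and B formed, C1 as silyl-protected carbinol and C2 as CH2 (racemic, one enantiomer drawn) | COc1cccc(OC)c1C(=O)c1c(O[Si](C(C)C)(C(C)C)C(C)C)cc(C)c(O)c1[C@H](O[Si](C)(C)C(C)(C)C)Cc1c(O)c(C)cc(O[Si](C(C)C)(C(C)C)C(C)C)c1C(=O)c1c(OC)cccc1OC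
A6 | alternative 3 | 3-[3-(2,6-dimethoxyphenyl)prop-2-ynoyl]-4-methoxy-5-methylphenyl acetate | COc1c(C)cc(OC(C)=O)cc1C(=O)C#Cc1c(OC)cccc1OC
A7 | alternative 3 | 3-acetoxy-2-(2,6-dimethoxybenzoyl)-6-methoxy-5-methylbenzenediazonium tetrafluoroborate | COc1c(C)cc(OC(C)=O)c(C(=O)c2c(OC)cccc2OC)c1[N+]#N.F[B-](F)(F)F
A8 | alternative 3 | acredinone A diacetate | O=C1C(c2c(OC)c(C)cc(OC(C)=O)c2C(=O)c2c(OC)cccc2OC)=C(c2c(OC)cccc2OC)c2c(OC(C)=O)cc(C)c(OC)c21
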